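**Assumptions**
- "Farnesyl" = (2E,6E)-3,7,11-trimethyldodeca-2,6,10-trien-1-yl. Ph3COOH is a reagent made from Ph3COH and H2O2 and is not counted as a step.
- The facial sense of the tartrate-mediated epoxidation is taken by analogy with 2-alkyl-5-(hydroxymethyl) quinone monoketals of the ambuic acid series and is written for L-(+)-DIPT. This assignment is from memory of that precedent; if the first rotation/CD check shows the antipode, D-(–)-DIPT is used with no other change.

**Retrosynthetic overview**
1. 9 ⇐ 7: acetylation and ketal hydrolysis in one flask; the carbonyl next to the CH2OAc-bearing carbon stays masked as a dimethyl ketal until the end.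
2. 7 ⇐ 6: the oxirane (the only ring made) by hydroxyl-directed, tartrate-controlled nucleophilic epoxidation of the farnesyl-bearing enone of a quinone monoketal, the counterpart of the epoxidation of the farnesylated quinol/quinone in yanuthone biosynthesis.
3. 6 ⇐ 4: para-oxygenation/dearomatisation of a farnesylated cresol-type phenol (counterpart of cresol → toluquinol).
4. 4 ⇐ 1 + 2: ortho-C-farnesylation of 3-hydroxybenzyl alcohol (counterpart of aromatic prenyl transfer).
5. Ring order: carbocycle bought as the arene and dearomatised in step 2; oxirane closed in step 3; no protecting groups.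

**Route**

Step 1
Reactants: 1 3-(hydroxymethyl)phenol; 2 (2E,6E)-farnesyl bromide
Product: 4 5-(hydroxymethyl)-2-farnesylphenol, via sodium 3-(hydroxymethyl)phenolate 3 (not isolated)
Conditions: NaH (1.05 equiv), PhMe, 0 °C → rt; then 2 (1.0 equiv), rt, 16 h
Reagents that add atoms: none
Why: Ortho-selective C-allylation of a sodium phenolate (tight ion pair in a non-polar solvent, SN2 on the primary allylic bromide with the 2E geometry kept) at the unhindered ortho position para to CH2OH; the site flanked by OH and CH2OH and O-alkylation are the minor paths, and no stereocentre is formed.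

Step 2
Reactants: 4 5-(hydroxymethyl)-2-farnesylphenol
Product: 6 5-(hydroxymethyl)-4,4-dimethoxy-2-farnesylcyclohexa-2,5-dien-1-one, via methoxyphenol 5 (not isolated)
Conditions: PhI(OAc)2 (2.2 equiv), MeOH, 0 °C, 30 min; NaHCO3 work-up
Reagents that add atoms: methanol, CO
Why: Two consecutive hypervalent-iodine oxidative dearomatisations in one flask (Pelter-type PhI(OAc)2/MeOH oxidation): MeOH adds para to give 5, which is oxidised again to the p-quinone monoketal, leaving the only carbonyl next to the farnesyl-bearing carbon so that just that enone double bond has a free β-CH; phenol oxidation is far faster than attack on the isolated trisubstituted alkenes, and no stereocentre is formed.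

Step 3
Reactants: 6 5-(hydroxymethyl)-4,4-dimethoxy-2-farnesylcyclohexa-2,5-dien-1-one
Product: 7 (1R,6S)-4-(hydroxymethyl)-5,5-dimethoxy-1-farnesyl-7-oxabicyclo[4.1.0]hept-3-en-2-one
Conditions: Ph3COOH (2.5 equiv), NaHMDS (2.2 equiv), L-(+)-DIPT (1.2 equiv), 4 Å MS, PhMe, –60 → –40 °C, 24 h; then aq. NH4Cl
Reagents that add atoms: trityl hydroperoxide, OOC(c1ccccc1)(c1ccccc1)c1ccccc1
Why: Hydroxyl-directed tartrate-mediated nucleophilic (Weitz–Scheffer-type) epoxidation: the sodium alkoxide of the CH2OH, the sodium tartrate and Ph3COO– form one aggregate that adds the peroxide to the β-CH of the α-farnesyl enone from one face (the other ring double bond is β,β-disubstituted and inert, the chain alkenes are not electrophilic), and closure of the enolate on O–O gives the cis-fused oxirane, so both stereocentres (1R,6S) are set together by the L-tartrate.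

Step 4
Reactants: 7 (1R,6S)-4-(hydroxymethyl)-5,5-dimethoxy-1-farnesyl-7-oxabicyclo[4.1.0]hept-3-en-2-one
Product: 9 (1R,6S)-4-(acetoxymethyl)-1-farnesyl-7-oxabicyclo[4.1.0]hept-3-ene-2,5-dione, via ketal acetate 8 (not isolated)
Conditions: Ac2O (1.3 equiv), Et3N (2 equiv), DMAP (5 mol %), MeCN, 0 °C, 1 h; then 48% aq. HF (excess), 0 °C → rt
Reagents that add atoms: acetic anhydride, CC(=O)OC(C)=O; water, O
Why: DMAP-catalysed acylation of the only hydroxyl followed in the same flask by acid-catalysed ketal hydrolysis; the acetate is made while it sits on the β-carbon of a mono-enone (no SN2′ loss) and the enedione is released only under acidic conditions that the α,β-epoxy ketone, the ester and the trisubstituted alkenes tolerate, the stereocentres being untouched.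

**Compound list**

1 | 3-(hydroxymethyl)phenol (3-hydroxybenzyl alcohol) | OCc1cccc(O)c1 | starting material
2 | (2E,6E)-farnesyl bromide | BrC/C=C(\C)CC/C=C(\C)CCC=C(C)C | starting material
3 | sodium 3-(hydroxymethyl)phenolate | [Na+].[O-]c1cccc(CO)c1 | intermediate
4 | 5-(hydroxymethyl)-2-farnesylphenol (4-farnesyl-3-hydroxybenzyl alcohol) | OCc1ccc(C/C=C(\C)CC/C=C(\C)CCC=C(C)C)c(O)c1 | intermediate
5 | 5-(hydroxymethyl)-4-methoxy-2-farnesylphenol | COc1cc(C/C=C(\C)CC/C=C(\C)CCC=C(C)C)c(O)cc1CO | intermediate
6 | 5-(hydroxymethyl)-4,4-dimethoxy-2-farnesylcyclohexa-2,5-dien-1-one | COC1(OC)C=C(C/C=C(\C)CC/C=C(\C)CCC=C(C)C)C(=O)C=C1CO | intermediate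
7 | (1R,6S)-4-(hydroxymethyl)-5,5-dimethoxy-1-farnesyl-7-oxabicyclo[4.1.0]hept-3-en-2-one | OCC1=CC(=O)[C@]2(C/C=C(\C)CC/C=C(\C)CCC=C(C)C)O[C@@H]2C1(OC)OC | intermediate
8 | (1R,6S)-4-(acetoxymethyl)-5,5-dimethoxy-1-farnesyl-7-oxabicyclo[4.1.0]hept-3-en-2-one | CC(=O)OCC1=CC(=O)[C@]2(C/C=C(\C)CC/C=C(\C)CCC=C(C)C)O[C@@H]2C1(OC)OC | intermediate
9 | (1R,6S)-4-(acetoxymethyl)-1-farnesyl-7-oxabicyclo[4.1.0]hept-3-ene-2,5-dione (CNP0301406.1) | CC(=O)OCC1=CC(=O)[C@]2(C/C=C(\C)CC/C=C(\C)CCC=C(C)C)O[C@@H]2C1=O | target

**Totals**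
Total step count: 4. Longest linear sequence: 4.

**Steps most likely to fail, with fallbacks**

Step 1 (O- versus C-alkylation and which ortho carbon reacts). The fallback sets out from 1 and comes back at 4; it fixes the position of the new C–C bond by a C–Br bond instead of by phenolate selectivity. Ortho-selective bromination of 1 (NBS, cat. i-Pr2NH, CH2Cl2, –20 °C) gives 2-bromo-5-(hydroxymethyl)phenol F1. Compound 2 is converted with Bu3SnLi (THF, –78 °C) into tributyl[(2E,6E)-farnesyl]stannane F2. Stille coupling of F1 with F2 (Pd(PPh3)4, LiCl, DMF, 80 °C) then gives 4 with the free hydroxyls left on.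

Step 3 (level and sense of enantioselection on a substrate with a long lipophilic chain). The fallback sets out from 6 and comes back at 9; it replaces reagent control by a covalently bound auxiliary and a separation of diastereomers. Transketalisation of 6 with (2R,4R)-pentane-2,4-diol (PPTS, PhH, 60 °C, MeOH removed) gives the C2-symmetric spiro-1,3-dioxane ketal F3. Epoxidation with Ph3COOK (Ph3COOH, KHMDS, THF, –35 °C) gives the (1R,6S)-epoxide of the spiro ketal F4 and its (1S,6R)-epoxide epimer F5, which are diastereomers and are separated on silica. F4 is acetylated (Ac2O, Et3N, DMAP) to the spiro-ketal acetate F6, and aq. HF/MeCN hydrolysis of F6 gives 9.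

Step 2 (two oxidations in one flask on a para-unsubstituted phenol; ortho-quinone ketals and over-oxidation compete). The fallback sets out from 2 and comes back at 6 by way of 5, now isolated; the para oxygen is bought instead of being installed oxidatively. Commercial 5-hydroxy-2-methoxybenzaldehyde F7 is reduced (NaBH4, MeOH, 0 °C) to 3-(hydroxymethyl)-4-methoxyphenol F8. Its sodium 3-(hydroxymethyl)-4-methoxyphenolate F9 (NaH, PhMe) is C-farnesylated with 2 as in step 1 to give 5. One clean oxidation (PhI(OAc)2 1.1 equiv, MeOH, 0 °C) then gives 6.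

**Further compounds**

F1 | step 1 | 2-bromo-5-(hydroxymethyl)phenol | OCc1ccc(Br)c(O)c1
F2 | step 1 | tributyl[(2E,6E)-farnesyl]stannane | CCCC[Sn](CCCC)(CCCC)C/C=C(\C)CC/C=C(\C)CCC=C(C)C
F3 | step 3 | (2R,4R)-pentane-2,4-diyl spiro ketal of 6 | OCC1=CC(=O)C(C/C=C(\C)CC/C=C(\C)CCC=C(C)C)=CC12O[C@H](C)C[C@@H](C)O2
F4 | step 3 | (1R,6S)-epoxide of F3 (epoxide configuration as in 7) | OCC1=CC(=O)[C@]2(C/C=C(\C)CC/C=C(\C)CCC=C(C)C)O[C@@H]2C13O[C@H](C)C[C@@H](C)O3
F5 | step 3 | (1S,6R)-epoxide of F3 (epoxide epimer of F4) | OCC1=CC(=O)[C@@]2(C/C=C(\C)CC/C=C(\C)CCC=C(C)C)O[C@H]2C13O[C@H](C)C[C@@H](C)O3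
F6 | step 3 | acetate of F4 | CC(=O)OCC1=CC(=O)[C@]2(C/C=C(\C)CC/C=C(\C)CCC=C(C)C)O[C@@H]2C13O[C@H](C)C[C@@H](C)O3
F7 | step 2 | 5-hydroxy-2-methoxybenzaldehyde | COc1ccc(O)cc1C=O
F8 | step 2 | 3-(hydroxymethyl)-4-methoxyphenol | COc1ccc(O)cc1CO
F9 | step 2 | sodium 3-(hydroxymethyl)-4-methoxyphenolate | [Na+].[O-]c1ccc(OC)c(CO)c1
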